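**Plan**

1. Lignan numbering is used: the tetrahydrofuran ring is O–C7(aryl)–C8(C9 arm)–C8′(benzyl)–C9′H2. The retrosynthesis cuts the C9–O ester bond first, then the ring bonds O–C7 and C7–C8 together, then the C8=C9 alkene of the resulting allylsilane and the C8′–C9′ bond.
2. The feature that allows the double ring cut is the ring itself. C7 sits between the ring oxygen and C8, C8 carries a one-carbon arm, the C7 aryl is cis to that arm and the C8′ benzyl is trans to it. An oxocarbenium ion at O=C7 closed by a (Z)-allylsilane should give this pattern, with C9 left as a vinyl group.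
3. Forward, the open chain holding C8′ and C9′ is built from dihydroferulic acid. The only ring closes in the key step as the vanillin-derived aldehyde is joined on. The vinyl group is then cut down to the C9 alcohol and the coumaroyl unit is attached last, before one global desilylation.
4. C8′ comes from a hydroxymethylation controlled by (R)-4-benzyloxazolidin-2-one. C7 and C8 are set in the cyclization relative to C8′. The (E)-alkene is bought with p-coumaric acid.

Key step: step 11

Remark: the three phenols are carried as triisopropylsilyl (TIPS) ethers and the C9′ oxygen as a triethylsilyl (TES) ether until the ring closure, and the five starting materials are taken as commercial.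

**Route**

Step 1
Reactants: 1 vanillin
Product: 2 3-methoxy-4-(triisopropylsilyloxy)benzaldehyde (fragment 1)
Conditions: TIPSCl, imidazole, DMF, rt
Reagents that add atoms: triisopropylsilyl chloride (TIPSCl), CC(C)[Si](Cl)(C(C)C)C(C)C
Why: Imidazole-mediated silylation of a phenol is routine, and the bulky aryl TIPS ether should survive the Lewis-acidic, basic and oxidative steps that follow until the final fluoride treatment.

Step 2
Reactants: 3 dihydroferulic acid
Product: 5 3-[3-methoxy-4-(triisopropylsilyloxy)phenyl]propanoic acid, via bis-silylated acid 4 (not isolated)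
Conditions: TIPSCl (2.3 equiv), imidazole, DMF, rt; then K2CO3, THF/MeOH/H2O, rt; 1 M HCl to pH 3
Reagents that add atoms: triisopropylsilyl chloride (TIPSCl), CC(C)[Si](Cl)(C(C)C)C(C)C
Why: Exhaustive silylation followed by selective hydrolysis of the much more labile silyl ester of 4 is the standard way to an O-silylated phenolic acid.

Step 3
Reactants: 5 3-[3-methoxy-4-(triisopropylsilyloxy)phenyl]propanoic acid, 6 (R)-4-benzyloxazolidin-2-one
Product: 8 (R)-4-benzyl-3-{3-[3-methoxy-4-(triisopropylsilyloxy)phenyl]propanoyl}oxazolidin-2-one, via mixed pivalic anhydride 7 (not isolated)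
Conditions: t-BuCOCl, Et3N, THF, −20 °C; then LiCl, 6, −20 °C → rt
Reagents that add atoms: none
Why: N-Acylation of an oxazolidinone through a mixed pivalic anhydride with LiCl/Et3N activation is a standard entry to Evans imides and avoids strong base near the aryl silyl ether.

Step 4
Reactants: 8 (R)-4-benzyl-3-{3-[3-methoxy-4-(triisopropylsilyloxy)phenyl]propanoyl}oxazolidin-2-one
Product: 10 (R)-4-benzyl-3-{(S)-3-hydroxy-2-[3-methoxy-4-(triisopropylsilyloxy)benzyl]propanoyl}oxazolidin-2-one, via trichlorotitanium enolate 9 (not isolated)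
Conditions: TiCl4 (1.05 equiv), i-Pr2NEt (1.1 equiv), CH2Cl2, 0 °C; then s-trioxane, TiCl4 (1.05 equiv), 0 °C; aq NH4Cl
Reagents that add atoms: s-trioxane (formaldehyde source), C1OCOCO1
Why: In this Evans titanium-enolate hydroxymethylation the chelated (Z)-enolate 9 should be attacked by TiCl4-activated formaldehyde on the face opposite the auxiliary benzyl group, which sets C8′ (S descriptor at this stage) and brings in C9′ with the future ring oxygen.

Step 5
Reactants: 10 (R)-4-benzyl-3-{(S)-3-hydroxy-2-[3-methoxy-4-(triisopropylsilyloxy)benzyl]propanoyl}oxazolidin-2-one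
Product: 11 (R)-4-benzyl-3-{(S)-2-[3-methoxy-4-(triisopropylsilyloxy)benzyl]-3-(triethylsilyloxy)propanoyl}oxazolidin-2-one
Conditions: TESCl, imidazole, CH2Cl2, 0 °C
Reagents that add atoms: triethylsilyl chloride (TESCl), CC[Si](Cl)(CC)CC
Why: Silylation of the primary alcohol as a TES ether gives a group that mild acid can later remove in the presence of the aryl TIPS ether and the allylsilane.

Step 6
Reactants: 11 (R)-4-benzyl-3-{(S)-2-[3-methoxy-4-(triisopropylsilyloxy)benzyl]-3-(triethylsilyloxy)propanoyl}oxazolidin-2-one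
Product: 12 (R)-2-[3-methoxy-4-(triisopropylsilyloxy)benzyl]-3-(triethylsilyloxy)propan-1-ol
Conditions: LiBH4, MeOH (1 equiv), THF, 0 °C
Reagents that add atoms: none
Why: Reductive cleavage of an N-acyloxazolidinone with LiBH4 gives the primary alcohol without touching the α-stereocentre and releases the auxiliary for recovery, and the low temperature should keep the TES group from migrating between the two oxygens.

Step 7
Reactants: 12 (R)-2-[3-methoxy-4-(triisopropylsilyloxy)benzyl]-3-(triethylsilyloxy)propan-1-ol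
Product: 13 (S)-2-[3-methoxy-4-(triisopropylsilyloxy)benzyl]-3-(triethylsilyloxy)propanal
Conditions: Dess–Martin periodinane, NaHCO3, CH2Cl2, 0 °C → rt; used crude at once
Reagents that add atoms: none
Why: Dess–Martin oxidation under bicarbonate buffer is a mild, non-basic method for α-branched β-silyloxy aldehydes, so the C8′ centre should stay intact if the aldehyde is used immediately.

Step 8
Reactants: 14 methyltriphenylphosphonium bromide
Product: 16 (2-trimethylsilylethyl)triphenylphosphonium iodide, via methylenetriphenylphosphorane 15 (not isolated)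
Conditions: n-BuLi, THF, 0 °C → rt; then ICH2SiMe3, rt
Reagents that add atoms: (iodomethyl)trimethylsilane, C[Si](C)(C)CI
Why: Deprotonation to the ylide and SN2 C-alkylation with the primary silylmethyl iodide is the standard preparation of this β-silylethyl phosphonium salt, which should crystallize from the mixture.

Step 9
Reactants: 13 (S)-2-[3-methoxy-4-(triisopropylsilyloxy)benzyl]-3-(triethylsilyloxy)propanal, 16 (2-trimethylsilylethyl)triphenylphosphonium iodide
Product: 18 (2R,3Z)-2-[3-methoxy-4-(triisopropylsilyloxy)benzyl]-1-(triethylsilyloxy)-5-(trimethylsilyl)pent-3-ene, via silylethylidene ylide 17 (not isolated)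
Conditions: 16, KN(SiMe3)2, THF, 0 °C; then 13, −78 °C → rt
Reagents that add atoms: none
Why: A Wittig olefination with a non-stabilized, lithium-free ylide should run under kinetic control through the cis-oxaphosphetane to the (Z)-allylsilane, and addition at −78 °C limits enolization of the α-branched aldehyde.

Step 10
Reactants: 18 (2R,3Z)-2-[3-methoxy-4-(triisopropylsilyloxy)benzyl]-1-(triethylsilyloxy)-5-(trimethylsilyl)pent-3-ene
Product: 19 (2R,3Z)-2-[3-methoxy-4-(triisopropylsilyloxy)benzyl]-5-(trimethylsilyl)pent-3-en-1-ol (fragment 2)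
Conditions: pyridinium p-toluenesulfonate (cat.), MeOH/CH2Cl2, 0 °C
Reagents that add atoms: none
Why: Acid-catalysed methanolysis cleaves a primary TES ether far faster than a hindered aryl TIPS ether, and pyridinium p-toluenesulfonate is too weak an acid to protodesilylate the allylsilane.

Step 11
Reactants: 19 (2R,3Z)-2-[3-methoxy-4-(triisopropylsilyloxy)benzyl]-5-(trimethylsilyl)pent-3-en-1-ol, 2 3-methoxy-4-(triisopropylsilyloxy)benzaldehyde
Product: 22 (2S,3R,4R)-2-[3-methoxy-4-(triisopropylsilyloxy)phenyl]-4-[3-methoxy-4-(triisopropylsilyloxy)benzyl]-3-vinyltetrahydrofuran, via trimethylsilyl ether 20 (not isolated), via oxocarbenium triflate 21 (not isolated)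
Conditions: Me3SiOTf (1.05 equiv), 2,6-lutidine (1.1 equiv), CH2Cl2, −78 °C; then 2 (1.2 equiv), Me3SiOTf (0.3 equiv), −78 °C, short; Et3N quench at −78 °C
Reagents that add atoms: none
Why: Catalytic Me3SiOTf condenses silyl ether 20 with aldehyde 2 to the (E)-oxocarbenium ion 21, whose carbon (C7) is attacked by the γ-carbon of the allylsilane (the future C8) so that the charge develops β to silicon, and loss of the silyl group then leaves the vinyl group on C8. The closest known reaction is the intramolecular Sakurai (allylsilane-terminated Prins-type) cyclization of 5-silylpent-3-en-1-ols with aldehydes, aromatic ones included, to 2-substituted 3-vinyltetrahydrofurans. The tetrahydrofuran ring (O, C7, C8, C8′, C9′) closes as a five-membered ring in a mode that is endo for the C=O+ unit and exo for the alkene, the six-membered Prins alternative being disfavoured because it would put the charge α to silicon. C8 is controlled by C8′: with the C8′–H bond eclipsing the (Z)-alkene to avoid A(1,3) strain with the CH2SiMe3 group, the tethered electrophile reaches C8 on the face away from the benzyl group, so vinyl and benzyl should end up trans. C7 is controlled by the alkene geometry: in the synclinal envelope transition state the (Z)-alkene lies over the oxocarbenium ion on the side of its aryl group, which should place aryl and vinyl cis. The step needs the kinetic 2,3-cis/3,4-trans isomer, which the (Z)-geometry and the pre-set C8′ centre secure, provided the reaction is kept short at −78 °C and quenched cold so that the electron-rich benzylic C7–O bond does not reionize.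

Step 12
Reactants: 22 (2S,3R,4R)-2-[3-methoxy-4-(triisopropylsilyloxy)phenyl]-4-[3-methoxy-4-(triisopropylsilyloxy)benzyl]-3-vinyltetrahydrofuran
Product: 25 {(2S,3S,4R)-2-[3-methoxy-4-(triisopropylsilyloxy)phenyl]-4-[3-methoxy-4-(triisopropylsilyloxy)benzyl]tetrahydrofuran-3-yl}methanol, via ozonide 23 (not isolated), via C8 aldehyde 24 (not isolated)
Conditions: O3, CH2Cl2, Sudan Red 7B, −78 °C; then NaBH4, MeOH, −78 → 0 °C
Reagents that add atoms: ozone, [O-][O+]=O
Why: Ozonolysis of the terminal vinyl group, which reacts with ozone much faster than the arenes and is followed with an indicator dye, and direct NaBH4 reduction of the ozonide through the aldehyde should give the C9 alcohol without isolating the epimerizable cis aldehyde, so the C8 configuration is kept.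

Step 13
Reactants: 26 (E)-p-coumaric acid
Product: 28 (E)-3-[4-(triisopropylsilyloxy)phenyl]acrylic acid (fragment 3), via bis-silylated acid 27 (not isolated)
Conditions: TIPSCl (2.3 equiv), imidazole, DMF, rt; then K2CO3, THF/MeOH/H2O, rt; 1 M HCl to pH 3
Reagents that add atoms: triisopropylsilyl chloride (TIPSCl), CC(C)[Si](Cl)(C(C)C)C(C)C
Why: The same bis-silylation and selective silyl ester hydrolysis as in step 2 masks the phenol, which would otherwise compete as a nucleophile in the esterification.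

Step 14
Reactants: 25 {(2S,3S,4R)-2-[3-methoxy-4-(triisopropylsilyloxy)phenyl]-4-[3-methoxy-4-(triisopropylsilyloxy)benzyl]tetrahydrofuran-3-yl}methanol, 28 (E)-3-[4-(triisopropylsilyloxy)phenyl]acrylic acid
Product: 29 {(2S,3S,4R)-2-[3-methoxy-4-(triisopropylsilyloxy)phenyl]-4-[3-methoxy-4-(triisopropylsilyloxy)benzyl]tetrahydrofuran-3-yl}methyl (E)-3-[4-(triisopropylsilyloxy)phenyl]acrylate
Conditions: 28 (1.2 equiv), DCC, 4-(dimethylamino)pyridine (cat.), CH2Cl2, 0 °C → rt
Reagents that add atoms: none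
Why: Steglich esterification of a primary alcohol with a cinnamic acid is reliable and nearly neutral, so the benzylic C7–O bond and the (E)-alkene should be left untouched.

Step 15
Reactants: 29 {(2S,3S,4R)-2-[3-methoxy-4-(triisopropylsilyloxy)phenyl]-4-[3-methoxy-4-(triisopropylsilyloxy)benzyl]tetrahydrofuran-3-yl}methyl (E)-3-[4-(triisopropylsilyloxy)phenyl]acrylate
Product: 30 {(2S,3S,4R)-2-(4-hydroxy-3-methoxyphenyl)-4-(4-hydroxy-3-methoxybenzyl)tetrahydrofuran-3-yl}methyl (E)-3-(4-hydroxyphenyl)acrylate (target CNP0119373.2)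
Conditions: Bu4NF (3.3 equiv), AcOH (3.5 equiv), THF, 0 °C
Reagents that add atoms: none
Why: Fluoride cleaves aryl silyl ethers quickly, and the acetic acid buffer keeps the phenoxide concentration low so that the ester should neither migrate nor hydrolyse and C7 is not scrambled through a quinone methide.

**Compound list**

1 | vanillin | COc1cc(C=O)ccc1O | starting material
2 | 3-methoxy-4-(triisopropylsilyloxy)benzaldehyde | COc1cc(C=O)ccc1O[Si](C(C)C)(C(C)C)C(C)C | intermediate
3 | dihydroferulic acid, 3-(4-hydroxy-3-methoxyphenyl)propanoic acid | COc1cc(CCC(=O)O)ccc1O | starting material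
4 | triisopropylsilyl 3-[3-methoxy-4-(triisopropylsilyloxy)phenyl]propanoate | COc1cc(CCC(=O)O[Si](C(C)C)(C(C)C)C(C)C)ccc1O[Si](C(C)C)(C(C)C)C(C)C | intermediate
5 | 3-[3-methoxy-4-(triisopropylsilyloxy)phenyl]propanoic acid | COc1cc(CCC(=O)O)ccc1O[Si](C(C)C)(C(C)C)C(C)C | intermediate
6 | (R)-4-benzyloxazolidin-2-one | O=C1N[C@H](Cc2ccccc2)CO1 | starting material
7 | mixed anhydride of 5 with pivalic acid | COc1cc(CCC(=O)OC(=O)C(C)(C)C)ccc1O[Si](C(C)C)(C(C)C)C(C)C | intermediate
8 | (R)-4-benzyl-3-{3-[3-methoxy-4-(triisopropylsilyloxy)phenyl]propanoyl}oxazolidin-2-one | COc1cc(CCC(=O)N2[C@H](Cc3ccccc3)COC2=O)ccc1O[Si](C(C)C)(C(C)C)C(C)C | intermediate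
9 | (Z)-trichlorotitanium enolate of 8 | COc1cc(C/C=C(\O[Ti](Cl)(Cl)Cl)N2[C@H](Cc3ccccc3)COC2=O)ccc1O[Si](C(C)C)(C(C)C)C(C)C | intermediate
10 | (R)-4-benzyl-3-{(S)-3-hydroxy-2-[3-methoxy-4-(triisopropylsilyloxy)benzyl]propanoyl}oxazolidin-2-one | COc1cc(C[C@@H](CO)C(=O)N2[C@H](Cc3ccccc3)COC2=O)ccc1O[Si](C(C)C)(C(C)C)C(C)C | intermediate
11 | (R)-4-benzyl-3-{(S)-2-[3-methoxy-4-(triisopropylsilyloxy)benzyl]-3-(triethylsilyloxy)propanoyl}oxazolidin-2-one | COc1cc(C[C@@H](CO[Si](CC)(CC)CC)C(=O)N2[C@H](Cc3ccccc3)COC2=O)ccc1O[Si](C(C)C)(C(C)C)C(C)C | intermediate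
12 | (R)-2-[3-methoxy-4-(triisopropylsilyloxy)benzyl]-3-(triethylsilyloxy)propan-1-ol | COc1cc(C[C@@H](CO[Si](CC)(CC)CC)CO)ccc1O[Si](C(C)C)(C(C)C)C(C)C | intermediate
13 | (S)-2-[3-methoxy-4-(triisopropylsilyloxy)benzyl]-3-(triethylsilyloxy)propanal | COc1cc(C[C@@H](CO[Si](CC)(CC)CC)C=O)ccc1O[Si](C(C)C)(C(C)C)C(C)C | intermediate
14 | methyltriphenylphosphonium bromide | C[P+](c1ccccc1)(c1ccccc1)c1ccccc1.[Br-] | starting material
15 | methylenetriphenylphosphorane | C=P(c1ccccc1)(c1ccccc1)c1ccccc1 | intermediate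
16 | (2-trimethylsilylethyl)triphenylphosphonium iodide | C[Si](C)(C)CC[P+](c1ccccc1)(c1ccccc1)c1ccccc1.[I-] | intermediate
17 | (2-trimethylsilylethylidene)triphenylphosphorane | C[Si](C)(C)CC=P(c1ccccc1)(c1ccccc1)c1ccccc1 | intermediate
18 | (2R,3Z)-2-[3-methoxy-4-(triisopropylsilyloxy)benzyl]-1-(triethylsilyloxy)-5-(trimethylsilyl)pent-3-ene | COc1cc(C[C@@H](CO[Si](CC)(CC)CC)/C=C\C[Si](C)(C)C)ccc1O[Si](C(C)C)(C(C)C)C(C)C | intermediate
19 | (2R,3Z)-2-[3-methoxy-4-(triisopropylsilyloxy)benzyl]-5-(trimethylsilyl)pent-3-en-1-ol | COc1cc(C[C@@H](CO)/C=C\C[Si](C)(C)C)ccc1O[Si](C(C)C)(C(C)C)C(C)C | intermediate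
20 | trimethylsilyl ether of 19 | COc1cc(C[C@@H](CO[Si](C)(C)C)/C=C\C[Si](C)(C)C)ccc1O[Si](C(C)C)(C(C)C)C(C)C | intermediate
21 | (E)-oxocarbenium triflate formed from 20 and 2 | COc1cc(C[C@@H](C/[O+]=C/c2ccc(O[Si](C(C)C)(C(C)C)C(C)C)c(OC)c2)/C=C\C[Si](C)(C)C)ccc1O[Si](C(C)C)(C(C)C)C(C)C.[O-]S(=O)(=O)C(F)(F)F | intermediate
22 | (2S,3R,4R)-2-[3-methoxy-4-(triisopropylsilyloxy)phenyl]-4-[3-methoxy-4-(triisopropylsilyloxy)benzyl]-3-vinyltetrahydrofuran | COc1cc(C[C@H]2CO[C@H](c3ccc(O[Si](C(C)C)(C(C)C)C(C)C)c(OC)c3)[C@@H]2C=C)ccc1O[Si](C(C)C)(C(C)C)C(C)C | intermediate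
23 | ozonide of 22, a 3-(1,2,4-trioxolan-3-yl)tetrahydrofuran (epimers at the trioxolane carbon) | COc1cc(C[C@H]2CO[C@H](c3ccc(O[Si](C(C)C)(C(C)C)C(C)C)c(OC)c3)[C@@H]2C4OCOO4)ccc1O[Si](C(C)C)(C(C)C)C(C)C | intermediate
24 | (2S,3R,4R)-2-[3-methoxy-4-(triisopropylsilyloxy)phenyl]-4-[3-methoxy-4-(triisopropylsilyloxy)benzyl]tetrahydrofuran-3-carbaldehyde | COc1cc(C[C@H]2CO[C@H](c3ccc(O[Si](C(C)C)(C(C)C)C(C)C)c(OC)c3)[C@@H]2C=O)ccc1O[Si](C(C)C)(C(C)C)C(C)C | intermediate
25 | {(2S,3S,4R)-2-[3-methoxy-4-(triisopropylsilyloxy)phenyl]-4-[3-methoxy-4-(triisopropylsilyloxy)benzyl]tetrahydrofuran-3-yl}methanol | COc1cc(C[C@H]2CO[C@H](c3ccc(O[Si](C(C)C)(C(C)C)C(C)C)c(OC)c3)[C@@H]2CO)ccc1O[Si](C(C)C)(C(C)C)C(C)C | intermediate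
26 | (E)-p-coumaric acid | OC(=O)/C=C/c1ccc(O)cc1 | starting material
27 | triisopropylsilyl (E)-3-[4-(triisopropylsilyloxy)phenyl]acrylate | CC(C)[Si](OC(=O)/C=C/c1ccc(O[Si](C(C)C)(C(C)C)C(C)C)cc1)(C(C)C)C(C)C | intermediate
28 | (E)-3-[4-(triisopropylsilyloxy)phenyl]acrylic acid | OC(=O)/C=C/c1ccc(O[Si](C(C)C)(C(C)C)C(C)C)cc1 | intermediate
29 | {(2S,3S,4R)-2-[3-methoxy-4-(triisopropylsilyloxy)phenyl]-4-[3-methoxy-4-(triisopropylsilyloxy)benzyl]tetrahydrofuran-3-yl}methyl (E)-3-[4-(triisopropylsilyloxy)phenyl]acrylate | COc1cc(C[C@H]2CO[C@H](c3ccc(O[Si](C(C)C)(C(C)C)C(C)C)c(OC)c3)[C@@H]2COC(=O)/C=C/c2ccc(O[Si](C(C)C)(C(C)C)C(C)C)cc2)ccc1O[Si](C(C)C)(C(C)C)C(C)C | intermediate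
30 | {(2S,3S,4R)-2-(4-hydroxy-3-methoxyphenyl)-4-(4-hydroxy-3-methoxybenzyl)tetrahydrofuran-3-yl}methyl (E)-3-(4-hydroxyphenyl)acrylate | COc1cc(C[C@H]2CO[C@H](c3ccc(O)c(OC)c3)[C@@H]2COC(=O)/C=C/c2ccc(O)cc2)ccc1O | target

**Step count**

Total: 15 steps. Longest linear sequence: 12 steps from dihydroferulic acid (steps 2, 3, 4, 5, 6, 7, 9, 10, 11, 12, 14, 15).

**Steps most likely to fail**

Step 11. The electron-rich aldehyde may condense slowly and reversibly, so that protodesilylation of the allylsilane competes with ring closure, or the product may reionize at the benzylic C7–O bond and drift to the 2,3-trans isomer. The fallback generates the oxocarbenium ion from a preformed α-acetoxy ether instead of by condensation. It sets out from 2, which is oxidized (NaClO2, NaH2PO4, 2-methyl-2-butene, t-BuOH/H2O, Pinnick oxidation) to 3-methoxy-4-(triisopropylsilyloxy)benzoic acid F1. Steglich esterification of F1 with alcohol 19 (DCC, 4-(dimethylamino)pyridine, CH2Cl2) should give the benzoate ester F2. Reduction with i-Bu2AlH at −78 °C gives the diisobutylaluminium hemiacetal F3, which is acetylated in the same flask (Ac2O, pyridine, 4-(dimethylamino)pyridine, −78 °C) to the α-acetoxy ether F4. Ionization of F4 with BF3·OEt2 in CH2Cl2 at −78 °C forms the same oxocarbenium ion stoichiometrically and without protic by-products, and the allylsilane closes the ring to 22, where the route is rejoined.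

Step 9. The basic ylide may enolize the α-branched β-silyloxy aldehyde, which would epimerize C8′ or eliminate triethylsilanol, and the (Z) selectivity may be incomplete. The fallback builds the (Z)-allylsilane by alkyne semi-hydrogenation instead of olefination. It sets out from aldehyde 13, which is converted under non-basic conditions (CBr4, PPh3, 2,6-lutidine, CH2Cl2, 0 °C, Corey–Fuchs) to the (R)-1,1-dibromoalkene F5. Treatment with n-BuLi (2.1 equiv, THF, −78 °C) gives the lithium acetylide F6, which is alkylated in the same flask with (trimethylsilyl)methyl triflate to the propargylsilane F7. Hydrogenation of F7 over Lindlar catalyst (Pd on CaCO3 poisoned with Pb(OAc)2, quinoline, H2) should deliver the (Z)-alkene and return to the route at 18.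

Step 12. Ozone may attack the two electron-rich arenes once the vinyl group is consumed, and the cis aldehyde may epimerize at C8 before it is reduced. The fallback cleaves the alkene through a diol instead. It sets out from 22, which is dihydroxylated (OsO4 cat., N-methylmorpholine N-oxide, acetone/H2O) to the 1,2-diol F8 as a mixture of carbinol epimers. Cleavage with NaIO4 in THF/pH 7 buffer at 0 °C gives aldehyde 24, which is reduced in the same flask with NaBH4 to return to the route at 25.

**Further compounds**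

F1 | step 11 | 3-methoxy-4-(triisopropylsilyloxy)benzoic acid | COc1cc(C(=O)O)ccc1O[Si](C(C)C)(C(C)C)C(C)C
F2 | step 11 | (2R,3Z)-2-[3-methoxy-4-(triisopropylsilyloxy)benzyl]-5-(trimethylsilyl)pent-3-en-1-yl 3-methoxy-4-(triisopropylsilyloxy)benzoate | COc1cc(C[C@@H](COC(=O)c2ccc(O[Si](C(C)C)(C(C)C)C(C)C)c(OC)c2)/C=C\C[Si](C)(C)C)ccc1O[Si](C(C)C)(C(C)C)C(C)C
F3 | step 11 | diisobutylaluminium hemiacetal of F2 (epimers at the acetal carbon) | COc1cc(C[C@@H](COC(O[Al](CC(C)C)CC(C)C)c2ccc(O[Si](C(C)C)(C(C)C)C(C)C)c(OC)c2)/C=C\C[Si](C)(C)C)ccc1O[Si](C(C)C)(C(C)C)C(C)C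
F4 | step 11 | α-acetoxy ether of 19 and the aryl aldehyde (epimers at the acetal carbon) | COc1cc(C[C@@H](COC(OC(C)=O)c2ccc(O[Si](C(C)C)(C(C)C)C(C)C)c(OC)c2)/C=C\C[Si](C)(C)C)ccc1O[Si](C(C)C)(C(C)C)C(C)C
F5 | step 9 | (R)-1,1-dibromo-3-[3-methoxy-4-(triisopropylsilyloxy)benzyl]-4-(triethylsilyloxy)but-1-ene | COc1cc(C[C@@H](CO[Si](CC)(CC)CC)C=C(Br)Br)ccc1O[Si](C(C)C)(C(C)C)C(C)C
F6 | step 9 | lithium acetylide of (R)-3-[3-methoxy-4-(triisopropylsilyloxy)benzyl]-4-(triethylsilyloxy)but-1-yne | COc1cc(C[C@@H](CO[Si](CC)(CC)CC)C#C[Li])ccc1O[Si](C(C)C)(C(C)C)C(C)C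
F7 | step 9 | (R)-2-[3-methoxy-4-(triisopropylsilyloxy)benzyl]-1-(triethylsilyloxy)-5-(trimethylsilyl)pent-3-yne | COc1cc(C[C@@H](CO[Si](CC)(CC)CC)C#CC[Si](C)(C)C)ccc1O[Si](C(C)C)(C(C)C)C(C)C
F8 | step 12 | 1-{(2S,3S,4R)-2-[3-methoxy-4-(triisopropylsilyloxy)phenyl]-4-[3-methoxy-4-(triisopropylsilyloxy)benzyl]tetrahydrofuran-3-yl}ethane-1,2-diol (epimers at the carbinol carbon) | COc1cc(C[C@H]2CO[C@H](c3ccc(O[Si](C(C)C)(C(C)C)C(C)C)c(OC)c3)[C@@H]2C(O)CO)ccc1O[Si](C(C)C)(C(C)C)C(C)C
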